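**Retrosynthetic overview**

1. The (E)-propenal arm is traced back through an aryl aldehyde and a benzylic alcohol to a methyl ester; a Wittig two-carbon extension is the last step.
2. Key disconnection: the C2–C3 bond of the 1,4-dioxane ring, CH(CH3)–CH(aryl). The aryl-bearing carbon C3 is taken out as a 3,4,5-trimethoxyphenyl carbene, which leaves a 2-methyl-1,3-benzodioxole (one-carbon ring expansion through an oxonium ylide and a [1,2]-Stevens shift).
3. Enabling feature: C2 and C3 of the dioxane ring each carry one of the two catechol oxygens (O1–C2–C3–O4). With C3 removed, C2 is an acetal carbon that can leave one oxygen as an oxocarbenium ion held by the other. The C8 methoxy group next to O1 and the C6 carbonyl group para to O1 tell the two oxygens apart, so the carbene should add to O4.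
4. Ring order: both benzene rings are bought. The five-membered 1,3-dioxole ring is made first by acetalisation of the catechol, then expanded to the six-membered 1,4-dioxane ring in the key step, which also joins the two aryl halves and sets both stereocentres.
5. The carbene precursor is the N-sulfonylhydrazone of 3,4,5-trimethoxybenzaldehyde.

Key step: step 3

Assumption: the sense of asymmetric induction of the chiral dirhodium tetracarboxylate cannot be predicted with confidence. Both antipodes of the catalyst are available, and the route is written for the one that leads to the (2S,3S) series.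

**Route**

Step 1
Reactants: 1 methyl 3,4-dihydroxy-5-methoxybenzoate
Product: 2 methyl 7-methoxy-2-methyl-1,3-benzodioxole-5-carboxylate (racemic)
Conditions: MeCH(OMe)2 (5 equiv), p-TsOH·H2O (5 mol %), toluene, 80 °C, MeOH removed over 4 Å MS
Reagents that add atoms: 1,1-dimethoxyethane CC(OC)OC
Why: Acid-catalysed transacetalisation, in which the catechol displaces both methoxy groups through an oxocarbenium ion and removal of methanol drives closure of the 1,3-dioxole ring; the acetal centre forms racemic, which is harmless because it is erased and reset in step 3.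

Step 2
Reactants: 3 3,4,5-trimethoxybenzaldehyde
Product: 4 N'-[(E)-(3,4,5-trimethoxyphenyl)methylidene]-2-(trifluoromethyl)benzenesulfonohydrazide
Conditions: 2-(CF3)C6H4SO2NHNH2 (1.0 equiv), MeOH, rt
Reagents that add atoms: 2-(trifluoromethyl)benzenesulfonohydrazide NNS(=O)(=O)c1ccccc1C(F)(F)F
Why: Condensation of an aldehyde with a sulfonyl hydrazide should give the crystalline N-sulfonylhydrazone, a bench-stable precursor of a non-stabilised aryldiazomethane (Bamford–Stevens chemistry) whose ortho-CF3 sulfinate leaves below room temperature.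

Step 3
Reactants: 2 methyl 7-methoxy-2-methyl-1,3-benzodioxole-5-carboxylate (racemic); 4 N'-[(E)-(3,4,5-trimethoxyphenyl)methylidene]-2-(trifluoromethyl)benzenesulfonohydrazide
Product: 7 methyl (2S,3S)-8-methoxy-2-methyl-3-(3,4,5-trimethoxyphenyl)-2,3-dihydro-1,4-benzodioxine-6-carboxylate, via 5-(diazomethyl)-1,2,3-trimethoxybenzene 5 (not isolated), via rhodium-bound oxonium ylide 6 (not isolated)
Conditions: 4 (1.5 equiv, in portions), NaH (1.6 equiv), Rh2(PTAD)4 (2 mol %, the enantiomer that delivers (2S,3S)-7), 4 Å MS, CH2Cl2, −20 to 0 °C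
Reagents that add atoms: none
Why: Proposed new method: NaH converts 4 into aryldiazomethane 5, the dirhodium catalyst turns 5 into a donor carbene, the acetal oxygen O3 of 2 (the one next to C4–H) adds to the carbene carbon to give the rhodium-bound oxonium ylide 6, the O3–C2 acetal bond ionises with the help of O1 to an oxocarbenium ion that stays tethered through the benzene ring to the α-aryloxybenzyl rhodium carbon, and this carbon attacks the oxocarbenium carbon, so that one carbon atom is inserted into the five-membered ring ([1,2]-Stevens shift). The closest known reaction type is the rhodium- or copper-catalysed ring expansion of 1,3-dioxolanes to 1,4-dioxanes by carbenes from diazo esters through oxonium ylides, and chiral dirhodium carboxylates are known to control insertions of acceptor-free aryl carbenes; untested are the aryl acetal, the donor carbene in this role and the asymmetric induction. The 1,4-dioxane ring closes by a 6-endo-trig attack of the benzylic carbon on the ring C=O+ unit, which forms the CH(aryl)–CH(CH3) bond. The aryl-bearing centre C3 of 7 is set by the chiral carboxylate pocket, because the non-stabilised benzylic carbon should stay on rhodium until the C–C bond forms, and the methyl-bearing centre C2 is set relative to it by closure through the half-chair with aryl and methyl both pseudo-equatorial (trans); because the acetal carbon passes through a planar oxocarbenium ion, both enantiomers of racemic 2 should converge on one product. The step needs O3 over O1 selectivity, secured by the C7 methoxy group that shields O1 and by the para ester that withdraws the lone pair of O1, and it needs ylide formation to outrun carbene dimerisation and acetal C–H insertion, secured by slow release of 5 at low temperature and by the fast ionisation open only to an acetal-derived ylide.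

Step 4
Reactants: 7 methyl (2S,3S)-8-methoxy-2-methyl-3-(3,4,5-trimethoxyphenyl)-2,3-dihydro-1,4-benzodioxine-6-carboxylate
Product: 8 [(2S,3S)-8-methoxy-2-methyl-3-(3,4,5-trimethoxyphenyl)-2,3-dihydro-1,4-benzodioxin-6-yl]methanol
Conditions: iBu2AlH (DIBAL-H, 2.5 equiv), CH2Cl2, −78 to 0 °C; aq. KNaC4H4O6 work-up
Reagents that add atoms: none
Why: Hydride reduction of the aryl ester through the aldehyde to the benzylic alcohol; the aryl alkyl ethers and both stereocentres, which are neither acidic nor next to a carbonyl group, should be untouched.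

Step 5
Reactants: 8 [(2S,3S)-8-methoxy-2-methyl-3-(3,4,5-trimethoxyphenyl)-2,3-dihydro-1,4-benzodioxin-6-yl]methanol
Product: 9 (2S,3S)-8-methoxy-2-methyl-3-(3,4,5-trimethoxyphenyl)-2,3-dihydro-1,4-benzodioxine-6-carbaldehyde
Conditions: MnO2 (10 equiv), CH2Cl2, rt
Reagents that add atoms: none
Why: MnO2 oxidises benzylic alcohols selectively to aryl aldehydes without over-oxidation and without touching the ether stereocentres.

Step 6
Reactants: 9 (2S,3S)-8-methoxy-2-methyl-3-(3,4,5-trimethoxyphenyl)-2,3-dihydro-1,4-benzodioxine-6-carbaldehyde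
Product: 10 (2E)-3-[(2S,3S)-8-methoxy-2-methyl-3-(3,4,5-trimethoxyphenyl)-2,3-dihydro-1,4-benzodioxin-6-yl]prop-2-enal
Conditions: Ph3P=CHCHO (1.2 equiv), toluene, 80 °C
Reagents that add atoms: (triphenylphosphoranylidene)acetaldehyde O=CC=P(c1ccccc1)(c1ccccc1)c1ccccc1
Why: Wittig olefination with the formyl-stabilised ylide should give the (E)-enal under thermodynamic control, and only a slight excess of ylide is used to limit a second extension of the product.

**Compound list**

1 | methyl 3,4-dihydroxy-5-methoxybenzoate | COC(=O)c1cc(O)c(O)c(OC)c1 | starting material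
2 | methyl 7-methoxy-2-methyl-1,3-benzodioxole-5-carboxylate (racemic) | COC(=O)c1cc(OC)c2OC(C)Oc2c1 | intermediate
3 | 3,4,5-trimethoxybenzaldehyde | COc1cc(C=O)cc(OC)c1OC | starting material
4 | N'-[(E)-(3,4,5-trimethoxyphenyl)methylidene]-2-(trifluoromethyl)benzenesulfonohydrazide | COc1cc(/C=N/NS(=O)(=O)c2ccccc2C(F)(F)F)cc(OC)c1OC | intermediate
5 | 5-(diazomethyl)-1,2,3-trimethoxybenzene (not isolated) | COc1cc(C=[N+]=[N-])cc(OC)c1OC | intermediate
6 | oxonium ylide of 2 at O3 carrying the (3,4,5-trimethoxyphenyl)methanide carbon (rhodium-bound in the flask, drawn metal-free, both acetal epimers, not isolated) | COC(=O)c1cc(OC)c2OC(C)[O+]([CH-]c3cc(OC)c(OC)c(OC)c3)c2c1 | intermediate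
7 | methyl (2S,3S)-8-methoxy-2-methyl-3-(3,4,5-trimethoxyphenyl)-2,3-dihydro-1,4-benzodioxine-6-carboxylate | COc1cc([C@@H]2Oc3cc(C(=O)OC)cc(OC)c3O[C@H]2C)cc(OC)c1OC | intermediate
8 | [(2S,3S)-8-methoxy-2-methyl-3-(3,4,5-trimethoxyphenyl)-2,3-dihydro-1,4-benzodioxin-6-yl]methanol | COc1cc([C@@H]2Oc3cc(CO)cc(OC)c3O[C@H]2C)cc(OC)c1OC | intermediate
9 | (2S,3S)-8-methoxy-2-methyl-3-(3,4,5-trimethoxyphenyl)-2,3-dihydro-1,4-benzodioxine-6-carbaldehyde | COc1cc([C@@H]2Oc3cc(C=O)cc(OC)c3O[C@H]2C)cc(OC)c1OC | intermediate
10 | (2E)-3-[(2S,3S)-8-methoxy-2-methyl-3-(3,4,5-trimethoxyphenyl)-2,3-dihydro-1,4-benzodioxin-6-yl]prop-2-enal | COc1cc([C@@H]2Oc3cc(/C=C/C=O)cc(OC)c3O[C@H]2C)cc(OC)c1OC | target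

**Step count**

Total steps: 6. Longest linear sequence: 5 steps (1 → 2 → 7 → 8 → 9 → 10).

**Steps most likely to fail**

Step 3 (proposed new method). Three processes may defeat it:
- The carbene may dimerise or insert into the acetal C–H bond before it is captured as the ylide.
- The ylide may form at the wrong acetal oxygen.
- Asymmetric induction may be lost if the benzylic carbon leaves rhodium before the ring closes.

The fallback uses known chemistry, sets out from 1 and comes back to the route at 7. Commercial methyl (R)-lactate is converted with MeNH(OMe)·HCl and iPrMgCl (THF, −20 °C) into (R)-2-hydroxy-N-methoxy-N-methylpropanamide F1. Mitsunobu etherification (PPh3, DIAD, THF, 0 °C to rt) of 1 with F1 should take place at the more acidic 4-hydroxyl, para to the ester, and with inversion, to give methyl 3-hydroxy-5-methoxy-4-{[(2S)-1-[methoxy(methyl)amino]-1-oxopropan-2-yl]oxy}benzoate F2. Treatment with 3,4,5-trimethoxyphenylmagnesium bromide (2.2 equiv, THF, −40 °C; the first equivalent is consumed by the phenol) should attack the chelating N-methoxy-N-methylamide ahead of the conjugated aryl ester (Weinreb ketone synthesis) and give methyl 3-hydroxy-5-methoxy-4-{[(2S)-1-oxo-1-(3,4,5-trimethoxyphenyl)propan-2-yl]oxy}benzoate F3. NaBH4 (MeOH, 0 °C) should reduce the ketone to methyl 3-hydroxy-4-{[(2S)-1-hydroxy-1-(3,4,5-trimethoxyphenyl)propan-2-yl]oxy}-5-methoxybenzoate F4 as a mixture of carbinol epimers. Acid (p-TsOH, toluene, rt to 50 °C) should ionise the electron-rich benzylic alcohol, and the free 3-hydroxyl should close the dioxane ring to the favoured trans isomer 7. The methyl-bearing centre comes from the lactate and is not touched.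

Step 1. The acetaldehyde oxocarbenium ion may attack ring carbons and cause oligomerisation, and closure of the five-membered aldehyde acetal on an electron-poor catechol may stay incomplete. The fallback sets out from 1 and comes back at 2. Transvinylation with vinyl acetate ([Ir(cod)Cl]2 1 mol %, Na2CO3, toluene, 100 °C) should give methyl 4-(ethenyloxy)-3-hydroxy-5-methoxybenzoate F5; vinylation at the other hydroxyl is equally acceptable, since both regioisomers lead to the same acetal. Catalytic pyridinium p-toluenesulfonate (CH2Cl2, rt) should then add the neighbouring phenol across the protonated vinyl ether in the Markovnikov sense and close the dioxole ring to 2.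

Step 6. The same ylide may olefinate the product enal a second time, and the (E) selectivity may be incomplete. The fallback sets out from 9 and comes back at 10. Horner–Wadsworth–Emmons olefination with triethyl phosphonoacetate (NaH, THF, 0 °C) should give ethyl (2E)-3-[(2S,3S)-8-methoxy-2-methyl-3-(3,4,5-trimethoxyphenyl)-2,3-dihydro-1,4-benzodioxin-6-yl]prop-2-enoate F6. iBu2AlH (CH2Cl2, −78 °C) should reduce it to (2E)-3-[(2S,3S)-8-methoxy-2-methyl-3-(3,4,5-trimethoxyphenyl)-2,3-dihydro-1,4-benzodioxin-6-yl]prop-2-en-1-ol F7, and MnO2 (CH2Cl2, rt) should oxidise the allylic alcohol to 10.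

**Further compounds**

F1 | step 3 | (R)-2-hydroxy-N-methoxy-N-methylpropanamide | C[C@@H](O)C(=O)N(C)OC
F2 | step 3 | methyl 3-hydroxy-5-methoxy-4-{[(2S)-1-[methoxy(methyl)amino]-1-oxopropan-2-yl]oxy}benzoate | C[C@H](Oc1c(O)cc(cc1OC)C(=O)OC)C(=O)N(C)OC
F3 | step 3 | methyl 3-hydroxy-5-methoxy-4-{[(2S)-1-oxo-1-(3,4,5-trimethoxyphenyl)propan-2-yl]oxy}benzoate | C[C@H](Oc1c(O)cc(cc1OC)C(=O)OC)C(=O)c1cc(OC)c(OC)c(OC)c1
F4 | step 3 | methyl 3-hydroxy-4-{[(2S)-1-hydroxy-1-(3,4,5-trimethoxyphenyl)propan-2-yl]oxy}-5-methoxybenzoate (both carbinol epimers) | C[C@H](Oc1c(O)cc(cc1OC)C(=O)OC)C(O)c1cc(OC)c(OC)c(OC)c1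
F5 | step 1 | methyl 4-(ethenyloxy)-3-hydroxy-5-methoxybenzoate | COC(=O)c1cc(O)c(OC=C)c(OC)c1
F6 | step 6 | ethyl (2E)-3-[(2S,3S)-8-methoxy-2-methyl-3-(3,4,5-trimethoxyphenyl)-2,3-dihydro-1,4-benzodioxin-6-yl]prop-2-enoate | COc1cc([C@@H]2Oc3cc(/C=C/C(=O)OCC)cc(OC)c3O[C@H]2C)cc(OC)c1OC
F7 | step 6 | (2E)-3-[(2S,3S)-8-methoxy-2-methyl-3-(3,4,5-trimethoxyphenyl)-2,3-dihydro-1,4-benzodioxin-6-yl]prop-2-en-1-ol | COc1cc([C@@H]2Oc3cc(/C=C/CO)cc(OC)c3O[C@H]2C)cc(OC)c1OC
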